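**Retrosynthetic overview**
1. The target comes from hydrolysis and deacetylation of a 1-aryl-1-methoxy-tetrahydronaphtho[2,3-c]furan. Its furan ketal (ring C) masks both the aryl ketone and the CH2OH.
2. The tricycle comes from an acyclic (R)-γ-hydroxy ketone plus one CH carbon from HC(OMe)3. Three bonds are cut (O–C ketal, Cα–CH, CH–aryl), and rings C and B close in one flask.
3. The (R)-γ-hydroxy ketone comes from a 3-arylpropanal and a phenacyl bromide by enantioselective enamine/photoredox α-alkylation, then aldehyde-selective reduction. This sets the only stereocentre.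
4. The 3-arylpropanal comes from eugenyl acetate by anti-Markovnikov oxidation. The phenacyl bromide comes from acetovanillone acetate.
5. Ring order: aromatic rings A (later fused) and D (aroyl) are bought. Ring C (dihydrofuran) closes first and ring B (carbocycle) second, both in step 4. Ring C is opened in step 5.

Assumption: both aryl acetate starting materials are taken as catalogue chemicals. Each is otherwise one Ac2O acetylation away from eugenol or acetovanillone.

**Step 1**
Reactants: 1 eugenyl acetate (4-allyl-2-methoxyphenyl acetate)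
Product: 4 2-methoxy-4-(3-oxopropyl)phenyl acetate, via trialkylborane 2 (not isolated), via trialkyl borate 3 (not isolated)
Conditions: BH3·THF (0.35 equiv), THF, 0 → 23 °C; then NMO (3 equiv), 4 Å MS, CH2Cl2, 40 °C, 1 h; then (n-Pr4N)RuO4 (5 mol %), 23 °C
Reagents that add atoms: N-methylmorpholine N-oxide, C[N+]1([O-])CCOCC1
Why: Anti-Markovnikov hydroboration puts boron on the terminal carbon, the amine N-oxide turns the three C–B bonds of 2 into borate 3, and Ley–Griffith perruthenate/NMO oxidation stops at the aldehyde under neutral, water-free conditions that leave the aryl acetate intact; no stereocentre is formed.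

**Step 2**
Reactants: 5 4-acetyl-2-methoxyphenyl acetate (acetovanillone acetate)
Product: 6 4-(2-bromoacetyl)-2-methoxyphenyl acetate
Conditions: Br2 (1.0 equiv), CHCl3, 0 → 23 °C
Reagents that add atoms: bromine, BrBr
Why: This is an acid-autocatalysed enol α-bromination of an aryl methyl ketone, and the ring is deactivated by the acyl and acetoxy groups, so only the CH3 group reacts.

**Step 3**
Reactants: 4 2-methoxy-4-(3-oxopropyl)phenyl acetate; 6 4-(2-bromoacetyl)-2-methoxyphenyl acetate
Product: 8 (3R)-1,4-bis(4-acetoxy-3-methoxyphenyl)-3-(hydroxymethyl)butan-1-one, via keto aldehyde 7 (not isolated)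
Conditions: 4 (2 equiv), 6 (1 equiv), (2R,5S)-2-tert-butyl-3,5-dimethylimidazolidin-4-one·TfOH (20 mol %), Ru(bpy)3Cl2 (0.5 mol %), 2,6-lutidine (2 equiv), degassed DMF, blue LED, 23 °C; extractive work-up, then NaBH4, CH2Cl2–MeOH (1:1), −78 °C
Reagents that add atoms: none
Why: In this enamine/photoredox dual catalysis (MacMillan-type asymmetric α-alkylation of aldehydes) the phenacyl radical from one-electron reduction of 6 adds to the open Si face of the E-enamine of 4 (the Re face is blocked by the catalyst methyl group), which gives the R centre, and NaBH4 at −78 °C then reduces only the aldehyde before it can epimerise, leaving the electron-rich aryl ketone and both acetates untouched.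

**Step 4 (key step)**
Reactants: 8 (3R)-1,4-bis(4-acetoxy-3-methoxyphenyl)-3-(hydroxymethyl)butan-1-one; 9 trimethyl orthoformate
Product: 12 (3aR)-1-(4-acetoxy-3-methoxyphenyl)-1,6-dimethoxy-1,3,3a,4-tetrahydronaphtho[2,3-c]furan-7-yl acetate (both C-1 epimers), via dihydrofuran 10 (not isolated), via dimethyl acetal 11 (not isolated)
Conditions: 9 (4 equiv), TfOH (15 mol %), CH2Cl2 (0.02 M), 8 added slowly at −30 °C, then → 23 °C; Et3N quench, aq NaHCO3 wash, product used crude
Reagents that add atoms: trimethyl orthoformate (9), COC(OC)OC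
Why: Proposed new method: TfOH and 9 dehydrate the γ-hydroxy ketone to cyclic enol ether 10 (ring C), whose β-carbon is captured much faster than any arene by the dimethoxycarbenium ion (the known acid-catalysed addition of orthoformates to 2,3-dihydrofurans) to give 11; ionisation of 11 gives an alkoxyallyl cation whose unhindered CH terminus is attacked by the ring A carbon para to OMe in a six-membered Friedel–Crafts closure (closest known reaction: Bougault/Bradsher-type cyclodehydration of α-formyl γ-aryl carbonyl compounds), and loss of MeOH followed by MeOH capture at the ketal carbon gives 12 (ring B); the C–H at the stereocentre sits on a cross-conjugated position of every cation involved, so it cannot be lost and the R configuration is carried through.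

**Step 5**
Reactants: 12 (3aR)-1-(4-acetoxy-3-methoxyphenyl)-1,6-dimethoxy-1,3,3a,4-tetrahydronaphtho[2,3-c]furan-7-yl acetate
Product: 14 [(3R)-7-hydroxy-3-(hydroxymethyl)-6-methoxy-3,4-dihydronaphthalen-2-yl](4-hydroxy-3-methoxyphenyl)methanone (target), via bisphenol ketal 13 (not isolated)
Conditions: K2CO3 (3 equiv), MeOH, N2, 0 → 23 °C; then 1 M aq HCl to pH 1, THF, 23 °C, 30 min
Reagents that add atoms: water, O
Why: Zemplén-type methanolysis frees both phenols while the ketal is stable to base, and the acidic work-up ionises the allylic, benzylic ketal so that water adds and ring C opens to the enone and the CH2OH group (ketal hydrolysis); C-3 is not enolisable and stays R.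

**Compound list**
1 | eugenyl acetate (4-allyl-2-methoxyphenyl acetate) | C=CCc1ccc(OC(C)=O)c(OC)c1 | starting material
2 | tris[3-(4-acetoxy-3-methoxyphenyl)propyl]borane | B(CCCc1ccc(OC(C)=O)c(OC)c1)(CCCc1ccc(OC(C)=O)c(OC)c1)CCCc1ccc(OC(C)=O)c(OC)c1 | intermediate
3 | tris[3-(4-acetoxy-3-methoxyphenyl)propyl] borate | B(OCCCc1ccc(OC(C)=O)c(OC)c1)(OCCCc1ccc(OC(C)=O)c(OC)c1)OCCCc1ccc(OC(C)=O)c(OC)c1 | intermediate
4 | 2-methoxy-4-(3-oxopropyl)phenyl acetate | O=CCCc1ccc(OC(C)=O)c(OC)c1 | intermediate
5 | 4-acetyl-2-methoxyphenyl acetate | CC(=O)c1ccc(OC(C)=O)c(OC)c1 | starting material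
6 | 4-(2-bromoacetyl)-2-methoxyphenyl acetate | O=C(CBr)c1ccc(OC(C)=O)c(OC)c1 | intermediate
7 | (2R)-2-(4-acetoxy-3-methoxybenzyl)-4-(4-acetoxy-3-methoxyphenyl)-4-oxobutanal | CC(=O)Oc1ccc(cc1OC)C(=O)C[C@H](C=O)Cc1ccc(OC(C)=O)c(OC)c1 | intermediate
8 | (3R)-1,4-bis(4-acetoxy-3-methoxyphenyl)-3-(hydroxymethyl)butan-1-one | CC(=O)Oc1ccc(cc1OC)C(=O)C[C@H](CO)Cc1ccc(OC(C)=O)c(OC)c1 | intermediate
9 | trimethyl orthoformate | COC(OC)OC | starting material
10 | (3R)-3-(4-acetoxy-3-methoxybenzyl)-5-(4-acetoxy-3-methoxyphenyl)-2,3-dihydrofuran | CC(=O)Oc1ccc(cc1OC)C1=C[C@@H](Cc2ccc(OC(C)=O)c(OC)c2)CO1 | intermediate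
11 | (3R)-3-(4-acetoxy-3-methoxybenzyl)-5-(4-acetoxy-3-methoxyphenyl)-4-(dimethoxymethyl)-2,3-dihydrofuran | CC(=O)Oc1ccc(cc1OC)C1=C(C(OC)OC)[C@@H](Cc2ccc(OC(C)=O)c(OC)c2)CO1 | intermediate
12 | (3aR)-1-(4-acetoxy-3-methoxyphenyl)-1,6-dimethoxy-1,3,3a,4-tetrahydronaphtho[2,3-c]furan-7-yl acetate (C-1 epimers) | COC1(c2ccc(OC(C)=O)c(OC)c2)OC[C@@H]2Cc3cc(OC)c(OC(C)=O)cc3C=C12 | intermediate
13 | (3aR)-1-(4-hydroxy-3-methoxyphenyl)-1,6-dimethoxy-1,3,3a,4-tetrahydronaphtho[2,3-c]furan-7-ol (C-1 epimers) | COC1(c2ccc(O)c(OC)c2)OC[C@@H]2Cc3cc(OC)c(O)cc3C=C12 | intermediate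
14 | [(3R)-7-hydroxy-3-(hydroxymethyl)-6-methoxy-3,4-dihydronaphthalen-2-yl](4-hydroxy-3-methoxyphenyl)methanone | COc1cc(C(=O)C2=Cc3cc(O)c(OC)cc3C[C@H]2CO)ccc1O | target

**Step count and risk**
Total steps: 5. Longest linear sequence: 4 (steps 1, 3, 4, 5).

Step 4 is the most likely to fail. Ring A could attack the ketone-derived cationic carbon directly and give a 1-aryl-3,4-dihydronaphthalene, or enol ether 10 could oligomerise. The fallback sets out from 8 and comes back at 14. It blocks ring C and builds ring B alone through two separate C–C bond formations. Ac2O/pyridine converts 8 into (2R)-2-(4-acetoxy-3-methoxybenzyl)-4-(4-acetoxy-3-methoxyphenyl)-4-oxobutyl acetate F1. Rieche formylation (Cl2CHOMe, TiCl4, CH2Cl2, −10 °C) para to OMe on ring A gives (2R)-2-(4-acetoxy-2-formyl-5-methoxybenzyl)-4-(4-acetoxy-3-methoxyphenyl)-4-oxobutyl acetate F2. HCl in MeOH (40 °C, then water) closes ring B by acid-catalysed intramolecular aldol condensation and removes the three acetates, giving 14.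

Step 3 is second. The radical chain could be terminated early, the ee could be low, or 7 could epimerise before reduction. The fallback sets out from 5 (used together with 4) and comes back at 7. It replaces the bromide/photoredox pair by oxidative enamine (SOMO) catalysis. TMSOTf/Et3N (CH2Cl2, 0 °C) turns 5 into 2-methoxy-4-[1-(trimethylsilyloxy)vinyl]phenyl acetate F3. This adds to the enamine radical cation generated from 4 with the 5-benzyl-2-tert-butyl-3-methylimidazolidin-4-one salt that leaves the same Si face open and (NH4)2Ce(NO3)6 (2 equiv, DME, −20 °C). Loss of the silyl group gives 7, which is reduced as before to 8.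

Step 1 is third. BH3 gives roughly 10 % internal hydroboration, and oxidation of borate 3 may be sluggish. The fallback sets out from 1 and comes back at 4. It oxidises first and reduces second. DDQ (2.2 equiv, wet dioxane, 23 °C) converts the allylarene into (E)-4-acetoxy-3-methoxycinnamaldehyde F4. Conjugate transfer hydrogenation (Hantzsch ester, Bn2NH·TFA cat., THF) or H2 over Pd/C in EtOAc then saturates only the C=C bond and gives 4.

**Further compounds**
F1 | step 4 | (2R)-2-(4-acetoxy-3-methoxybenzyl)-4-(4-acetoxy-3-methoxyphenyl)-4-oxobutyl acetate | CC(=O)Oc1ccc(cc1OC)C(=O)C[C@H](COC(C)=O)Cc1ccc(OC(C)=O)c(OC)c1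
F2 | step 4 | (2R)-2-(4-acetoxy-2-formyl-5-methoxybenzyl)-4-(4-acetoxy-3-methoxyphenyl)-4-oxobutyl acetate | CC(=O)Oc1ccc(cc1OC)C(=O)C[C@H](COC(C)=O)Cc1cc(OC)c(OC(C)=O)cc1C=O
F3 | step 3 | 2-methoxy-4-[1-(trimethylsilyloxy)vinyl]phenyl acetate | C=C(O[Si](C)(C)C)c1ccc(OC(C)=O)c(OC)c1
F4 | step 1 | (E)-4-acetoxy-3-methoxycinnamaldehyde | CC(=O)Oc1ccc(/C=C/C=O)cc1OC
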